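**Retrosynthetic overview**
1. Target 11 comes from (2S)-5,7-bis(prenyloxy)flavanone 8 by a europium-catalysed para-Claisen–Cope shift of the 5-O-prenyl group to C8, which also frees the 5-OH and leaves C2 untouched.
2. 8 comes from 2'-hydroxychalcone 7 by a catalytic enantioselective oxa-Michael closure of the O1–C2 bond. This is the key step: it forms ring C (the only ring made; rings A and B are bought) and sets C2.
3. 7 comes from acetophenone 4 and benzaldehyde 5 (Claisen–Schmidt); 4 comes from 2',4',6'-trihydroxyacetophenone 1 and two equivalents of prenyl bromide 2.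
4. Chalcone 7 has only one free OH, so the ring closure has one possible regiochemical outcome; the C-prenyl group is delivered later from oxygen, so no direct C-prenylation is needed.

Assumption: the sense of induction of the new catalyst in step 3 cannot be predicted with certainty; the catalyst enantiomer (from D- or L-tert-leucine) that gives the (2S) flavanone is chosen after a first run (checked by circular dichroism and chiral HPLC).

**Step 1**
Reactants: 1 2',4',6'-trihydroxyacetophenone (dried from the commercial monohydrate); 2 prenyl bromide (1-bromo-3-methylbut-2-ene)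
Product: 4 1-[2-hydroxy-4,6-bis(3-methylbut-2-enyloxy)phenyl]ethanone, via 4-O-prenyl monoether 3 (not isolated)
Conditions: 2 (2.2 equiv), K2CO3 (2.5 equiv), acetone, reflux, 8 h
Reagents that add atoms: none
Why: Williamson etherification; K2CO3 ionises the free 4-OH first and then one of the two equivalent ortho-OH groups, while the last OH stays locked in its hydrogen bond to the acetyl carbonyl and is not alkylated by 2.2 equiv of bromide; no stereocenter is formed.

**Step 2**
Reactants: 4 1-[2-hydroxy-4,6-bis(3-methylbut-2-enyloxy)phenyl]ethanone; 5 benzaldehyde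
Product: 7 (E)-1-[2-hydroxy-4,6-bis(3-methylbut-2-enyloxy)phenyl]-3-phenylprop-2-en-1-one (2'-hydroxy-4',6'-bis(prenyloxy)chalcone), via aldol adduct 6 (not isolated)
Conditions: 5 (1.2 equiv), KOH (6 equiv), EtOH, 0 °C to rt, 36 h; then cold 1 M HCl to pH 4
Reagents that add atoms: none
Why: Claisen–Schmidt condensation; the acetyl enolate adds to benzaldehyde and the aldol adduct loses water by E1cB to the conjugated (E)-enone, the prenyl ethers are inert to KOH, and the chalcone stays open as its phenoxide until the cold acid quench; no stereocenter remains.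

**Step 3**
Reactants: 7 (E)-2'-hydroxy-4',6'-bis(prenyloxy)chalcone
Product: 8 (2S)-5,7-bis(3-methylbut-2-enyloxy)-2-phenylchroman-4-one
Conditions: 1-[3,5-bis(trifluoromethyl)phenyl]-3-[3,3-dimethyl-1-{[tris(4-methoxyphenyl)-λ5-phosphanylidene]amino}butan-2-yl]thiourea (preformed, 10 mol %, using the enantiomer that gives the (2S) flavanone), toluene (0.1 M), −20 °C, 24–48 h; AcOH (0.2 equiv) at −20 °C, silica plug; recrystallise to raise ee
Reagents that add atoms: none
Why: Proposed new method: enantioselective 6-endo-trig oxa-Michael ring closure of an unactivated 2'-hydroxychalcone by a bifunctional iminophosphorane (superbase)–thiourea catalyst. The iminophosphorane fully deprotonates the chelated 2'-OH, which tertiary-amine catalysts ionise only slightly; the two thiourea N–H bonds hold the enone carbonyl and then the developing enolate, while the P=N(+)–H unit stays ion-paired to the phenoxide, so the phenoxide oxygen adds to one face of C-β inside a tight chiral ion pair and the same N–H then protonates C3. The 6'-prenyloxy group twists the aryl ketone out of plane, which places the phenoxide over C-β and makes closure strongly downhill, so at −20 °C with an acid quench at full conversion the retro-oxa-Michael path to the racemate is suppressed and C2 is set as (S) under catalyst control. The closest known reaction types are the cinchona-alkaloid-catalysed cyclisation of 2'-hydroxychalcones (modest ee), the thiourea-catalysed cyclisation of α-ester-activated chalcones, and iminophosphorane-catalysed intramolecular oxa-Michael additions of alcohols to unsaturated esters and amides.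

**Step 4**
Reactants: 8 (2S)-5,7-bis(3-methylbut-2-enyloxy)-2-phenylchroman-4-one
Product: 11 (2S)-5-hydroxy-8-(3-methylbut-2-enyl)-7-(3-methylbut-2-enyloxy)-2-phenylchroman-4-one, via C6 Claisen dienone 9 (not isolated), via C8 Cope dienone 10 (not isolated)
Conditions: Eu(fod)3 [Eu(C10H10F7O2)3, fod = 6,6,7,7,8,8,8-heptafluoro-2,2-dimethyloctane-3,5-dionate] (10 mol %), CHCl3, 60 °C, sealed tube, 18 h
Reagents that add atoms: none
Why: Lewis-acid-catalysed para-Claisen–Cope rearrangement; trivalent europium chelates the C4 carbonyl and the 5-ether oxygen and triggers the [3,3] shift of the 5-O-prenyl group to C6 (9), a second [3,3] (Cope) shift through the C7=C8 bond moves it to C8 as a normal prenyl group (10), and enolisation gives the chelated 5-phenol; the unchelated 7-O-prenyl ether needs far higher temperature to rearrange and C2 is not involved, so the (S) configuration is kept.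

**Compound list**
1 | 1-(2,4,6-trihydroxyphenyl)ethanone (2',4',6'-trihydroxyacetophenone) | CC(=O)c1c(O)cc(O)cc1O | starting material
2 | 1-bromo-3-methylbut-2-ene (prenyl bromide) | CC(C)=CCBr | starting material
3 | 1-[2,6-dihydroxy-4-(3-methylbut-2-enyloxy)phenyl]ethanone | CC(=O)c1c(O)cc(OCC=C(C)C)cc1O | intermediate (not isolated)
4 | 1-[2-hydroxy-4,6-bis(3-methylbut-2-enyloxy)phenyl]ethanone | CC(=O)c1c(O)cc(OCC=C(C)C)cc1OCC=C(C)C | intermediate
5 | benzaldehyde | O=Cc1ccccc1 | starting material
6 | 3-hydroxy-1-[2-hydroxy-4,6-bis(3-methylbut-2-enyloxy)phenyl]-3-phenylpropan-1-one (racemic aldol adduct) | OC(CC(=O)c1c(O)cc(OCC=C(C)C)cc1OCC=C(C)C)c1ccccc1 | intermediate (not isolated)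
7 | (E)-1-[2-hydroxy-4,6-bis(3-methylbut-2-enyloxy)phenyl]-3-phenylprop-2-en-1-one | O=C(/C=C/c1ccccc1)c1c(O)cc(OCC=C(C)C)cc1OCC=C(C)C | intermediate
8 | (2S)-5,7-bis(3-methylbut-2-enyloxy)-2-phenylchroman-4-one | CC(C)=CCOc1cc(OCC=C(C)C)c2c(c1)O[C@H](c1ccccc1)CC2=O | intermediate
9 | (2S)-6-(2-methylbut-3-en-2-yl)-7-(3-methylbut-2-enyloxy)-2-phenyl-2,3-dihydrochromene-4,5(6H)-dione (C6 epimers) | C=CC(C)(C)C1C(OCC=C(C)C)=CC2=C(C1=O)C(=O)C[C@@H](c1ccccc1)O2 | intermediate (not isolated)
10 | (2S)-8-(3-methylbut-2-enyl)-7-(3-methylbut-2-enyloxy)-2-phenyl-2,3-dihydrochromene-4,5(8H)-dione (C8 epimers) | CC(C)=CCC1C(OCC=C(C)C)=CC(=O)C2=C1O[C@H](c1ccccc1)CC2=O | intermediate (not isolated)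
11 | (2S)-5-hydroxy-8-(3-methylbut-2-enyl)-7-(3-methylbut-2-enyloxy)-2-phenylchroman-4-one | CC(C)=CCOc1cc(O)c2c(c1CC=C(C)C)O[C@H](c1ccccc1)CC2=O | target

**Totals and risks**
Total step count: 4. Longest linear sequence: 4 steps (1 → 4 → 7 → 8 → 11).

Step 3 (proposed new step): the risks are low enantiomeric excess or erosion by retro-oxa-Michael reaction. The fallback uses known chemistry; it sets out from chalcone 7 and comes back at 8. Chalcone 7 is cyclised with NaOAc in refluxing EtOH to racemic 5,7-bis(3-methylbut-2-enyloxy)-2-phenylchroman-4-one F1. F1 is then resolved kinetically by asymmetric transfer hydrogenation with RhCl(C5Me5)[(R,R)-TsDPEN] (TsDPEN = monoanion of N-tosyl-1,2-diphenylethane-1,2-diamine, 1 mol %) and HCO2H/Et3N in EtOAc at rt, run to about 55 % conversion. By the usual sense of this catalyst class, the (2R) ketone is reduced to (2R,4R)-cis-5,7-bis(3-methylbut-2-enyloxy)-2-phenylchroman-4-ol F2, and the unreacted (2S) ketone 8 is recovered by chromatography (at most 50 %). The prenyl alkenes are not reduced under these conditions.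

Step 4: the risks are competing ortho-Claisen product (6-(1,1-dimethylallyl) isomer), partial reaction of the 7-O-prenyl ether, and loss of ee at C2 (check by chiral HPLC). The fallback masks O7 so that the rearrangement runs on the substrate type for which it is established, and the 7-O-prenyl group is put on last; it sets out from 1 and comes back at 11.
- Compound 1 with MOMCl (1.05 equiv) and iPr2NEt in CH2Cl2 at 0 °C gives 1-[2,6-dihydroxy-4-(methoxymethoxy)phenyl]ethanone F3.
- F3 with prenyl bromide 2 (1.1 equiv) and K2CO3 in acetone gives 1-[2-hydroxy-4-(methoxymethoxy)-6-(3-methylbut-2-enyloxy)phenyl]ethanone F4.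
- F4 with benzaldehyde 5 and KOH in EtOH gives (E)-1-[2-hydroxy-4-(methoxymethoxy)-6-(3-methylbut-2-enyloxy)phenyl]-3-phenylprop-2-en-1-one F5.
- F5 is closed as in step 3 (or by the fallback to step 3) to (2S)-7-(methoxymethoxy)-5-(3-methylbut-2-enyloxy)-2-phenylchroman-4-one F6.
- F6 with Eu(fod)3 (10 mol %) in CHCl3 at 60 °C gives (2S)-5-hydroxy-7-(methoxymethoxy)-8-(3-methylbut-2-enyl)-2-phenylchroman-4-one F7.
- F7 with dilute HCl in MeOH at rt gives (2S)-5,7-dihydroxy-8-(3-methylbut-2-enyl)-2-phenylchroman-4-one F8.
- F8 undergoes a base-free Mitsunobu etherification of the free 7-OH (3-methylbut-2-en-1-ol, PPh3, DIAD, THF, 0 °C; the chelated 5-OH does not react) to give 11.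

Step 1: the risks are C-prenylation of the electron-rich ring and over-alkylation, which lower the yield of 4. The fallback replaces the phenoxide/allyl bromide pair by a redox condensation; it sets out from 1 and comes back at 4. Compound 1 is treated with 3-methylbut-2-en-1-ol (2.1 equiv), PPh3 and DIAD in THF at 0 °C to rt (double Mitsunobu etherification). No free ambident phenoxide is present, so O-alkylation of the 4-OH and one ortho-OH is favoured and the chelated OH is left; no new compound is made on this way (F0).

**Further compounds**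
F1 | step 3 | racemic 5,7-bis(3-methylbut-2-enyloxy)-2-phenylchroman-4-one | CC(C)=CCOc1cc(OCC=C(C)C)c2c(c1)OC(c1ccccc1)CC2=O
F2 | step 3 | (2R,4R)-5,7-bis(3-methylbut-2-enyloxy)-2-phenylchroman-4-ol | CC(C)=CCOc1cc(OCC=C(C)C)c2c(c1)O[C@@H](c1ccccc1)C[C@H]2O
F3 | step 4 | 1-[2,6-dihydroxy-4-(methoxymethoxy)phenyl]ethanone | CC(=O)c1c(O)cc(OCOC)cc1O
F4 | step 4 | 1-[2-hydroxy-4-(methoxymethoxy)-6-(3-methylbut-2-enyloxy)phenyl]ethanone | CC(=O)c1c(O)cc(OCOC)cc1OCC=C(C)C
F5 | step 4 | (E)-1-[2-hydroxy-4-(methoxymethoxy)-6-(3-methylbut-2-enyloxy)phenyl]-3-phenylprop-2-en-1-one | O=C(/C=C/c1ccccc1)c1c(O)cc(OCOC)cc1OCC=C(C)C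
F6 | step 4 | (2S)-7-(methoxymethoxy)-5-(3-methylbut-2-enyloxy)-2-phenylchroman-4-one | COCOc1cc(OCC=C(C)C)c2c(c1)O[C@H](c1ccccc1)CC2=O
F7 | step 4 | (2S)-5-hydroxy-7-(methoxymethoxy)-8-(3-methylbut-2-enyl)-2-phenylchroman-4-one | COCOc1cc(O)c2c(c1CC=C(C)C)O[C@H](c1ccccc1)CC2=O
F8 | step 4 | (2S)-5,7-dihydroxy-8-(3-methylbut-2-enyl)-2-phenylchroman-4-one | CC(C)=CCc1c(O)cc(O)c2c1O[C@H](c1ccccc1)CC2=O
F0 | step 1 | none | none
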